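**Assumptions:** The acyl chain in the target SMILES is a C30 unit (triacontanoate, carbonyl carbon included). The target has no stereocenters, so no enantioselective step is needed.

## Retrosynthetic overview
1. Remove the phenol tBu group last. Disconnect the ester C–O bond and the benzylic C–H by anti-Markovnikov addition of triacontanoic acid across 4-tert-butoxystyrene. This is the proposed new photoredox step.
2. Build the C30 acid from two C15 pieces by Cu-catalysed coupling of C15H31MgBr with 15-bromopentadecanoic acid, which comes from ring-opening ω-pentadecalactone.
3. No new rings are formed. The benzene ring is purchased, and the only other ring (the macrolactone) is opened in step 1.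

## Route

**Step 1**
Reactants: 1 (ω-pentadecalactone, oxacyclohexadecan-2-one)
Product: 2 (15-bromopentadecanoic acid)
Conditions: 48% aq. HBr, H2SO4 (cat.), 100 °C, 16 h
Reagents that add atoms: hydrogen bromide, Br
Why: Acid-promoted SN2 opening of the lactone by bromide at the primary alkyl–oxygen carbon gives the ω-bromo acid (lactone-to-bromo-acid cleavage).

**Step 2**
Reactants: 3 (1-bromopentadecane)
Product: 4 (pentadecylmagnesium bromide)
Conditions: Mg turnings, I2 (cat.), THF, reflux, 2 h
Reagents that add atoms: magnesium, [Mg]
Why: Standard Grignard formation from a primary alkyl bromide.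

**Step 3**
Reactants: 2 (15-bromopentadecanoic acid), 4 (pentadecylmagnesium bromide, 2.5 equiv)
Product: 5 (triacontanoic acid)
Conditions: Li2CuCl4 (3 mol%), THF, –10 °C to 25 °C, 12 h; then aq. HCl
Reagents that add atoms: none
Why: The first equivalent of Grignard deprotonates the acid to give a carboxylate that tolerates the reaction. The remaining Grignard then couples with the primary C–Br bond under Cu catalysis (Schlosser/Fouquet-type alkyl–alkyl coupling), joining C15 and C15 to give C30.

**Step 4**
Reactants: 5 (triacontanoic acid, 1.0 equiv), 6 (4-tert-butoxystyrene, 2.5 equiv)
Product: 7 (4-tert-butoxyphenethyl triacontanoate)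
Conditions: Mes-Acr-Ph+ BF4– (2.5 mol%), PhSSPh (10 mol%), 2,4,6-collidine (20 mol%), PhCF3/DCE 1:1 (0.05 M), 45 °C, 450 nm LEDs, 24 h
Reagents that add atoms: none (the acid and alkene combine in full; the catalysts do not remain in the product)
Why: Proposed new method: the excited acridinium oxidises the electron-rich 4-tBuO-styrene to its radical cation, the collidinium triacontanoate adds at the terminal CH2 to give a p-alkoxy-stabilised benzylic radical, and thiol/thiyl H-atom transfer delivers the benzylic H and turns over the catalysts. The closest known reaction is photoredox anti-Markovnikov hydroacyloxylation of tri- and 1,2-disubstituted alkenes. It has not been shown for terminal vinylarenes, which tend to polymerise or dimerise via the radical cation, nor for a waxy C30 acid. Excess styrene, moderate dilution, 45 °C and an ion-paired carboxylate should favour addition over oligomerisation. No stereocenter is formed.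

**Step 5**
Reactants: 7 (4-tert-butoxyphenethyl triacontanoate)
Product: 8 (Basalethanolide B, 4-hydroxyphenethyl triacontanoate)
Conditions: TFA, Et3SiH (3 equiv, cation scavenger), CH2Cl2, 0 °C to 25 °C, 3 h; then aq. NaHCO3 wash
Reagents that add atoms: none (TFA and Et3SiH leave no atoms in the product; the tBu group is lost as isobutane/isobutene)
Why: Acidolysis of the aryl tert-butyl ether via the tBu cation leaves the primary alkyl ester untouched (standard tBu ether deprotection).

## Compound list
1 | ω-pentadecalactone (oxacyclohexadecan-2-one) | O=C1CCCCCCCCCCCCCCO1 | starting material
2 | 15-bromopentadecanoic acid | OC(=O)CCCCCCCCCCCCCCBr | intermediate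
3 | 1-bromopentadecane | CCCCCCCCCCCCCCCBr | starting material
4 | pentadecylmagnesium bromide | CCCCCCCCCCCCCCC[Mg]Br | intermediate
5 | triacontanoic acid | CCCCCCCCCCCCCCCCCCCCCCCCCCCCCC(=O)O | intermediate
6 | 4-tert-butoxystyrene | C=Cc1ccc(OC(C)(C)C)cc1 | starting material
7 | 4-tert-butoxyphenethyl triacontanoate | CCCCCCCCCCCCCCCCCCCCCCCCCCCCCC(=O)OCCc1ccc(OC(C)(C)C)cc1 | intermediate
8 | Basalethanolide B (4-hydroxyphenethyl triacontanoate) | CCCCCCCCCCCCCCCCCCCCCCCCCCCCCC(=O)OCCc1ccc(O)cc1 | target

## Summary
Total steps: 5. Longest linear sequence: 4 (steps 1, 3, 4, 5, starting from 1). The Grignard preparation (step 2) is a convergent branch.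

Three steps most likely to fail:
1. **Step 4 (proposed new step).** Styrene oligomerisation, Markovnikov regioisomer formation or poor solubility of the C30 acid could lower the yield.
   - Fallback: drop steps 4 and 5 and esterify commercial tyrosol with 5 directly. Use Novozym 435 (lipase) in toluene/tBuOH at 60 °C with 4 Å molecular sieves, which is chemoselective for the primary alcohol over the phenol.
2. **Step 3.** The poorly soluble magnesium carboxylate, triacontane from Grignard homocoupling and incomplete conversion could all reduce the yield.
   - Fallback: buy commercial triacontanoic acid. Alternatively, use cross-Kolbe electrolysis of stearic acid with monomethyl tetradecanedioate (MeOH, Pt electrodes), followed by LiOH hydrolysis.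
3. **Step 1.** Ring-opening of the macrolactone may be incomplete or give oligomeric esters.
   - Fallback: hydrolyse 1 with KOH/EtOH–H2O to 15-hydroxypentadecanoic acid, then brominate under Appel conditions (CBr4, PPh3) to give 2.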